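**Strategy.** The route rests on disconnecting the bond between the lactone α-carbon C4 and the quaternary carbon C5, the one bond shared by the γ-lactone and cyclohexene ring A. An ester-tethered intramolecular Diels–Alder reaction of a (2Z,4E)-5-(2-furyl)pentadienoate with a (Z)-trisubstituted allylic alcohol unit forms C4–C5 and C1–C10 at once, closing both rings and setting C1, C5 and C10 with the trans relation of C19 and H-10 that a cyclic dienophile could not deliver. The acyclic triene carries a single silyloxy stereocentre (the later C9 carbonyl) that steers the diene face; rings B and C are then annulated by aldol and hydroalkylation steps.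

Key step: step 11

Remark 1 (numbering used in all names): C1–C10 are the decalin carbons (C1 carries the furan, C2 the free hydroxyl, C3=C4 the lactone alkene, C5 the quaternary carbon, C7 the acetoxy group, C8 the secondary methyl C17, C9 the quaternary methyl C20). C11–C12 are the CH2–C=O bridge, C13–C16 the furan carbons (C16 on C1, C13 on C12), C18 the lactone carbonyl on C4 and C19 the lactone CH2 on C5. β is the face of H-10, α the face of C19.
Remark 2: compounds 1, 2, 4, 6, 9, 12 and 13 are taken as commercially available.
Remark 3: the sense of facial induction in step 11 is assigned by the allylic 1,3-strain model; because the controlling C9 carbinol is oxidised in step 13, the (S)-hydroxy ester would be used instead should the sense prove opposite.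

Step 1
Reactants: 1 3-bromofuran-2-carbaldehyde; 2 ethynyltriisopropylsilane
Product: 3 3-[(triisopropylsilyl)ethynyl]furan-2-carbaldehyde
Conditions: PdCl2(PPh3)2 (2 mol %), CuI (4 mol %), Et3N, THF, 50 °C
Reagents that add atoms: none
Why: Sonogashira coupling, in which the ortho-formyl group activates the 3-bromofuran toward oxidative addition; no stereocentre is formed.

Step 2
Reactants: 3 3-[(triisopropylsilyl)ethynyl]furan-2-carbaldehyde; 4 (triphenylphosphoranylidene)acetaldehyde
Product: 5 (E)-3-{3-[(triisopropylsilyl)ethynyl]furan-2-yl}prop-2-enal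
Conditions: toluene, 80 °C
Reagents that add atoms: none
Why: Wittig olefination with the stabilised formylmethylene ylide, which should give the (E)-enal.

Step 3
Reactants: 5 (E)-3-{3-[(triisopropylsilyl)ethynyl]furan-2-yl}prop-2-enal; 6 methyl 2-[bis(2,2,2-trifluoroethoxy)phosphoryl]acetate
Product: 7 methyl (2Z,4E)-5-{3-[(triisopropylsilyl)ethynyl]furan-2-yl}penta-2,4-dienoate
Conditions: KHMDS (KN(SiMe3)2), 18-crown-6, THF, −78 °C
Reagents that add atoms: none
Why: Still–Gennari variant of the Horner–Wadsworth–Emmons reaction, in which the electron-poor trifluoroethyl phosphonate makes elimination faster than equilibration, so the new C3=C4 bond should form with (Z) geometry while the existing (E) bond is untouched.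

Step 4
Reactants: 7 methyl (2Z,4E)-5-{3-[(triisopropylsilyl)ethynyl]furan-2-yl}penta-2,4-dienoate
Product: 8 (2Z,4E)-5-{3-[(triisopropylsilyl)ethynyl]furan-2-yl}penta-2,4-dienoic acid
Conditions: LiOH, THF/H2O, 0 °C; then aq. HCl to pH 3
Reagents that add atoms: lithium hydroxide, [Li+].[OH-]
Why: Ester saponification at low temperature, which should keep the (2Z) geometry and the triisopropylsilyl alkyne intact.

Step 5
Reactants: 9 methyl (R)-2-hydroxybutanoate
Product: 10 methyl (R)-2-[(tert-butyldimethylsilyl)oxy]butanoate
Conditions: TBSCl, imidazole, DMF, rt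
Reagents that add atoms: tert-butyl(chloro)dimethylsilane, CC(C)(C)[Si](C)(C)Cl
Why: Imidazole-promoted silyl ether formation at the secondary alcohol; the stereocentre (later C9) is not touched.

Step 6
Reactants: 10 methyl (R)-2-[(tert-butyldimethylsilyl)oxy]butanoate
Product: 11 (R)-2-[(tert-butyldimethylsilyl)oxy]butanal
Conditions: DIBAL-H (i-Bu2AlH), CH2Cl2, −78 °C
Reagents that add atoms: none
Why: Partial ester reduction through a tetrahedral aluminate that is stable at −78 °C; the α-silyloxy aldehyde is used directly to avoid epimerisation.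

Step 7
Reactants: 12 ethyl 2-[bis(2-methylphenoxy)phosphoryl]acetate; 13 tert-butyl(2-iodoethoxy)dimethylsilane
Product: 14 ethyl 2-[bis(2-methylphenoxy)phosphoryl]-4-[(tert-butyldimethylsilyl)oxy]butanoate (racemic)
Conditions: NaH, DMF, 0 °C to rt
Reagents that add atoms: none
Why: SN2 C-alkylation of the sodium phosphonoacetate enolate by the primary iodide.

Step 8
Reactants: 14 ethyl 2-[bis(2-methylphenoxy)phosphoryl]-4-[(tert-butyldimethylsilyl)oxy]butanoate; 11 (R)-2-[(tert-butyldimethylsilyl)oxy]butanal
Product: 15 ethyl (R,Z)-4-[(tert-butyldimethylsilyl)oxy]-2-{2-[(tert-butyldimethylsilyl)oxy]ethyl}hex-2-enoate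
Conditions: NaH, THF, −78 to 0 °C
Reagents that add atoms: none
Why: Ando-type (Z)-selective Horner–Wadsworth–Emmons olefination, in which the diaryl phosphonate should give the trisubstituted enoate with the ester carbon (future C19) cis to the carbinol carbon (future C9), the low temperature protecting the α-stereocentre.

Step 9
Reactants: 15 ethyl (R,Z)-4-[(tert-butyldimethylsilyl)oxy]-2-{2-[(tert-butyldimethylsilyl)oxy]ethyl}hex-2-enoate
Product: 16 (R,Z)-4-[(tert-butyldimethylsilyl)oxy]-2-{2-[(tert-butyldimethylsilyl)oxy]ethyl}hex-2-en-1-ol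
Conditions: DIBAL-H (i-Bu2AlH), CH2Cl2, −78 °C
Reagents that add atoms: none
Why: 1,2-Reduction of the enoate to the allylic alcohol with retention of alkene geometry.

Step 10
Reactants: 16 (R,Z)-4-[(tert-butyldimethylsilyl)oxy]-2-{2-[(tert-butyldimethylsilyl)oxy]ethyl}hex-2-en-1-ol; 8 (2Z,4E)-5-{3-[(triisopropylsilyl)ethynyl]furan-2-yl}penta-2,4-dienoic acid
Product: 17 triene ester: the (2Z,4E)-dienoate 8 esterified at the C19 oxygen of allylic alcohol 16
Conditions: PPh3, DIAD, THF, 0 °C to rt
Reagents that add atoms: none
Why: Mitsunobu esterification, which activates the alcohol and not the acid, so the (2Z)-dienoic acid is not exposed to acyl-transfer catalysts that isomerise it and the primary allylic centre reacts by direct SN2 displacement.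

Step 11
Reactants: 17 triene ester
Product: 18 cycloadduct: cis-fused γ-lactone on cyclohexene ring A (C2=C3; H-4 β; C19 α) with 2-(TBS-oxy)ethyl on C5 (β); (R)-1-(TBS-oxy)propyl on C10 (α; H-10 β); 3-(TIPS-ethynyl)furan-2-yl on C1 (β)
Conditions: toluene (0.005 M), BHT (cat.), 170 °C, sealed tube, base-washed glassware
Reagents that add atoms: none
Why: Thermal, concerted but asynchronous intramolecular Diels–Alder reaction (ester-tethered nona-1,3,8-triene type) in which the dienoate C1=C2–C3=C4 adds across the C5=C10 alkene, forming C4–C5 and C1–C10. The three-atom tether C18–O–C19 sits on the (Z) position of the diene and can therefore reach only the exo position of the dienophile, so the γ-lactone closes cis-fused through the tether while ring A closes as the cyclohexene of the [4+2] event. Suprafacial addition carries the cis relation of C19 and C9 in the alkene into the C19(α)/H-10(β) trans relation of the future decalin, and the (4E) geometry together with the exo tether places the furan on C1 anti to C19; C4 is set cis to C19 and is erased later. Absolute control comes from C9: allylic 1,3-strain with C19 holds H-9 in the alkene plane and the diene should add to the face opposite the silyloxy group. The step needs π-facial selectivity and integrity of the (2Z)-dienoate, secured by the pairing of the Z-alkene with the allylic stereocentre, base-washed glassware and a radical inhibitor. The closest known reaction type is the formation of cis-fused bicyclic lactones from (Z)-diene esters on heating.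

Step 12
Reactants: 18 cycloadduct
Product: 19 diol: as 18 but with 2-hydroxyethyl on C5; (R)-1-hydroxypropyl on C10; 3-ethynylfuran-2-yl on C1
Conditions: TBAF (Bu4NF), AcOH, THF, 0 °C to rt
Reagents that add atoms: none
Why: Fluoride-mediated desilylation cleaves both silyl ethers and the alkynyl C–Si bond, acetic acid buffering the medium so that the β,γ-unsaturated lactone is not isomerised prematurely.

Step 13
Reactants: 19 diol
Product: 20 keto-aldehyde: C7 aldehyde (CH2CHO on C5) and C9 ethyl ketone (propanoyl on C10); lactone still β,γ-unsaturated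
Conditions: Dess–Martin periodinane, CH2Cl2, 0 °C to rt
Reagents that add atoms: none
Why: Dess–Martin oxidation converts the primary alcohol into the C7 aldehyde and the secondary alcohol into the C9 ketone, which erases the controlling stereocentre; C10 should keep its configuration because its acyl group is already equatorial on ring A.

Step 14
Reactants: 20 keto-aldehyde
Product: 22 tricyclic ketol (trans-fused rings A/B; conjugated 18,19-olide with C3=C4; 7β-OH; 8α-methyl; 9-oxo; 1β-(3-ethynylfuran-2-yl)), via conjugated keto-aldehyde 21 (not isolated)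
Conditions: TBD (1,5,7-triazabicyclo[4.4.0]dec-5-ene, 0.2 equiv), THF, 0 °C to rt
Reagents that add atoms: none
Why: Base catalysis first moves the alkene into conjugation (C3=C4) and then promotes a reversible intramolecular aldol addition (6-enolendo-exo-trig) of the C8 enolate to the C7 aldehyde, closing ring B as the trans-fused chair; under thermodynamic control the hydroxyl should be equatorial at C7 (β, since an axial hydroxyl would be 1,3-diaxial to C19) and the methyl equatorial at C8 (α).

Step 15
Reactants: 22 tricyclic ketol
Product: 23 9-methylene alcohol: as 22 but with an exocyclic C9=CH2 in place of the ketone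
Conditions: Zn, CH2Br2, TiCl4, THF/CH2Cl2, 0 °C to rt
Reagents that add atoms: dibromomethane, BrCBr
Why: Takai–Lombardo methylenation, in which the non-basic zinc–titanium methylene reagent should olefinate the hindered, enolisable C9 ketone without retro-aldol cleavage or epimerisation and leave the lactone, alkyne and free hydroxyl untouched.

Step 16
Reactants: 23 9-methylene alcohol
Product: 24 7β-acetate of 23
Conditions: Ac2O, pyridine, DMAP (cat.), CH2Cl2, 0 °C to rt
Reagents that add atoms: acetic anhydride, CC(=O)OC(C)=O
Why: DMAP-catalysed acetylation of the equatorial C7 hydroxyl, free of any β-elimination pathway because C9 is no longer a carbonyl.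

Step 17
Reactants: 24 7β-acetate
Product: 26 2-deoxy pentacycle (target skeleton with CH2 at C2; ring C closed; 9α-methyl; C12 ketone), via furyl methyl ketone 25 (not isolated)
Conditions: (IPr)AuCl (5 mol %), AgSbF6 (5 mol %), H2O (2 equiv), 1,4-dioxane, 60 °C then 100 °C [IPr = 1,3-bis(2,6-diisopropylphenyl)imidazol-2-ylidene]
Reagents that add atoms: water, O
Why: Gold-catalysed Markovnikov hydration of the terminal alkyne gives the furyl methyl ketone, whose enol then adds to the gold-activated 1,1-disubstituted alkene in an intramolecular Markovnikov hydroalkylation (Conia-ene type), C11 being delivered to C9 from the equatorial β side by the tether from the β-furan while the axial C19 methylene blocks the α side, so ring C should close trans-fused and the former methylene carbon becomes the axial α methyl C20.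

Step 18
Reactants: 26 2-deoxy pentacycle
Product: 27 2-oxo compound (ene-dione: C2 ketone conjugated through C3=C4 to the lactone)
Conditions: Rh2(cap)4 (1 mol %; cap = caprolactamate), t-BuOOH (70% aq., 5 equiv), 1,2-dichloroethane, 40 °C
Reagents that add atoms: tert-butyl hydroperoxide, CC(C)(C)OO
Why: Allylic oxidation by tert-butylperoxy radicals generated on the dirhodium caprolactamate catalyst converts C2, the only allylic methylene and the γ-position of the unsaturated lactone, into a ketone.

Step 19
Reactants: 27 2-oxo compound
Product: 28 target CNP0182929.2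
Conditions: NaBH4, CeCl3·7H2O, MeOH, −78 °C
Reagents that add atoms: none
Why: Luche reduction, in which cerium-activated borohydride should reduce the most electrophilic ene-dione carbonyl at C2 in a 1,2-sense ahead of the hindered furyl ketone, axial hydride delivery from the β face (anti to the axial H-1) giving the equatorial 2α-alcohol trans to the furan.

**Compound list**

1 | 3-bromofuran-2-carbaldehyde | O=Cc1occc1Br | starting material
2 | ethynyltriisopropylsilane | C#C[Si](C(C)C)(C(C)C)C(C)C | starting material
3 | 3-[(triisopropylsilyl)ethynyl]furan-2-carbaldehyde | O=Cc1occc1C#C[Si](C(C)C)(C(C)C)C(C)C | intermediate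
4 | (triphenylphosphoranylidene)acetaldehyde | O=CC=P(c1ccccc1)(c1ccccc1)c1ccccc1 | starting material
5 | (E)-3-{3-[(triisopropylsilyl)ethynyl]furan-2-yl}prop-2-enal | O=C/C=C/c1occc1C#C[Si](C(C)C)(C(C)C)C(C)C | intermediate
6 | methyl 2-[bis(2,2,2-trifluoroethoxy)phosphoryl]acetate | COC(=O)CP(=O)(OCC(F)(F)F)OCC(F)(F)F | starting material
7 | methyl (2Z,4E)-5-{3-[(triisopropylsilyl)ethynyl]furan-2-yl}penta-2,4-dienoate | COC(=O)/C=C\C=C\c1occc1C#C[Si](C(C)C)(C(C)C)C(C)C | intermediate
8 | (2Z,4E)-5-{3-[(triisopropylsilyl)ethynyl]furan-2-yl}penta-2,4-dienoic acid | OC(=O)/C=C\C=C\c1occc1C#C[Si](C(C)C)(C(C)C)C(C)C | intermediate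
9 | methyl (R)-2-hydroxybutanoate | CC[C@@H](O)C(=O)OC | starting material
10 | methyl (R)-2-[(tert-butyldimethylsilyl)oxy]butanoate | CC[C@@H](O[Si](C)(C)C(C)(C)C)C(=O)OC | intermediate
11 | (R)-2-[(tert-butyldimethylsilyl)oxy]butanal | CC[C@@H](O[Si](C)(C)C(C)(C)C)C=O | intermediate
12 | ethyl 2-[bis(2-methylphenoxy)phosphoryl]acetate | CCOC(=O)CP(=O)(Oc1ccccc1C)Oc1ccccc1C | starting material
13 | tert-butyl(2-iodoethoxy)dimethylsilane | CC(C)(C)[Si](C)(C)OCCI | starting material
14 | ethyl 2-[bis(2-methylphenoxy)phosphoryl]-4-[(tert-butyldimethylsilyl)oxy]butanoate (racemic) | CCOC(=O)C(CCO[Si](C)(C)C(C)(C)C)P(=O)(Oc1ccccc1C)Oc1ccccc1C | intermediate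
15 | ethyl (R,Z)-4-[(tert-butyldimethylsilyl)oxy]-2-{2-[(tert-butyldimethylsilyl)oxy]ethyl}hex-2-enoate | CC[C@@H](O[Si](C)(C)C(C)(C)C)/C=C(/CCO[Si](C)(C)C(C)(C)C)C(=O)OCC | intermediate
16 | (R,Z)-4-[(tert-butyldimethylsilyl)oxy]-2-{2-[(tert-butyldimethylsilyl)oxy]ethyl}hex-2-en-1-ol | CC[C@@H](O[Si](C)(C)C(C)(C)C)/C=C(/CCO[Si](C)(C)C(C)(C)C)CO | intermediate
17 | triene ester of alcohol 16 with acid 8 | CC[C@@H](O[Si](C)(C)C(C)(C)C)/C=C(/CCO[Si](C)(C)C(C)(C)C)COC(=O)/C=C\C=C\c1occc1C#C[Si](C(C)C)(C(C)C)C(C)C | intermediate
18 | cycloadduct: cis-fused γ-lactone/cyclohexene (C2=C3) with bis-silyl ether side chains and silylalkynyl furan | CC[C@@H](O[Si](C)(C)C(C)(C)C)[C@H]1[C@H](c2occc2C#C[Si](C(C)C)(C(C)C)C(C)C)C=C[C@H]2C(=O)OC[C@@]12CCO[Si](C)(C)C(C)(C)C | intermediate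
19 | diol with terminal alkyne | CC[C@@H](O)[C@H]1[C@H](c2occc2C#C)C=C[C@H]2C(=O)OC[C@@]12CCO | intermediate
20 | keto-aldehyde (β,γ-unsaturated lactone) | CCC(=O)[C@H]1[C@H](c2occc2C#C)C=C[C@H]2C(=O)OC[C@@]12CC=O | intermediate
21 | conjugated keto-aldehyde (C3=C4) | CCC(=O)[C@H]1[C@H](c2occc2C#C)CC=C2C(=O)OC[C@@]12CC=O | intermediate
22 | tricyclic ketol (7β-OH, 8α-Me, 9-oxo) | O[C@H]1C[C@@]23COC(=O)C2=CC[C@@H](c4occc4C#C)[C@@H]3C(=O)[C@@H]1C | intermediate
23 | 9-methylene alcohol | O[C@H]1C[C@@]23COC(=O)C2=CC[C@@H](c4occc4C#C)[C@@H]3C(=C)[C@@H]1C | intermediate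
24 | 7β-acetate of 23 | CC(=O)O[C@H]1C[C@@]23COC(=O)C2=CC[C@@H](c4occc4C#C)[C@@H]3C(=C)[C@@H]1C | intermediate
25 | furyl methyl ketone (3-acetylfuran, exocyclic alkene intact) | CC(=O)O[C@H]1C[C@@]23COC(=O)C2=CC[C@@H](c4occc4C(C)=O)[C@@H]3C(=C)[C@@H]1C | intermediate
26 | 2-deoxy pentacycle | CC(=O)O[C@H]1C[C@@]23COC(=O)C2=CC[C@H]2c4occc4C(=O)C[C@@](C)([C@@H]1C)[C@@H]23 | intermediate
27 | 2-oxo compound (ene-dione) | CC(=O)O[C@H]1C[C@@]23COC(=O)C2=CC(=O)[C@H]2c4occc4C(=O)C[C@@](C)([C@@H]1C)[C@@H]23 | intermediate
28 | CNP0182929.2 | CC(=O)O[C@H]1C[C@@]23COC(=O)C2=C[C@H](O)[C@H]2c4occc4C(=O)C[C@@](C)([C@@H]1C)[C@@H]23 | target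

**Totals.** 19 steps in all; longest linear sequence 14 steps (9 → 10 → 11 → 15 → 16 → 17 → 18 → 19 → 20 → 22 → 23 → 24 → 26 → 27 → 28; the branch from 1 is equally long).

**Steps most likely to fail**

Step 11. The cycloaddition may be slow, because the ester tether must leave its preferred s-trans conformation and the dienophile is unactivated; thermal Z-to-E isomerisation of the dienoate or loss of facial selectivity could then compete. The fallback sets out from 17 and changes the tether to an acetal. Reductive acetylation of the ester (DIBAL-H, CH2Cl2, −78 °C; then Ac2O, pyridine, DMAP) should give the α-acetoxy ether F1, whose sp3 acetal carbon removes the ester conformational penalty while keeping the tether on the (Z) position. Heating (toluene, 130–150 °C) should give the cycloadduct acetal F2 by the same exo-tether mode. K2CO3 in MeOH should free the lactol F3, and Ag2CO3 on Celite (toluene, reflux) should oxidise it to lactone 18, where the route is rejoined.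

Step 17. The alkene may migrate to endocyclic positions, or hydration may occur without carbon–carbon bond formation, since a seven-membered closure is slower than the usual five- and six-membered cases. The fallback sets out from 24 and replaces the catalytic hydroalkylation by a stepwise cationic alkylation. Hydration alone with the same gold catalyst at 60 °C should allow the methyl ketone 25 to be isolated. HCl in Et2O/CH2Cl2 at −40 °C should add across the exocyclic alkene to give the tertiary chloride F4. TMSOTf and Et3N should convert the ketone into the silyl enol ether F5. ZnCl2 (cat., CH2Cl2, −40 °C) should ionise the chloride so that the enol ether carbon C11 alkylates C9 (tert-alkylation of a silyl enol ether), returning to 26.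

Step 18. Hydrogen abstraction at the tertiary furfurylic C1–H or oxidative degradation of the furan may compete under the peroxy-radical conditions. The fallback sets out from 26 and avoids free radicals. SeO2 in 1,4-dioxane at 80 °C (ene reaction followed by 2,3-sigmatropic shift) should hydroxylate C2 to the allylic alcohol F6, either C2 epimer being usable. Dess–Martin periodinane should then oxidise F6 to the ene-dione 27, where the route is rejoined.

**Further compounds**

F1 | step 11 | α-acetoxy ether from reductive acetylation of 17 (C18 epimers) | CC[C@@H](O[Si](C)(C)C(C)(C)C)/C=C(/CCO[Si](C)(C)C(C)(C)C)COC(OC(C)=O)/C=C\C=C\c1occc1C#C[Si](C(C)C)(C(C)C)C(C)C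
F2 | step 11 | cycloadduct lactol acetate (C18 epimers) | CC[C@@H](O[Si](C)(C)C(C)(C)C)[C@H]1[C@H](c2occc2C#C[Si](C(C)C)(C(C)C)C(C)C)C=C[C@H]2C(OC(C)=O)OC[C@@]12CCO[Si](C)(C)C(C)(C)C
F3 | step 11 | cycloadduct lactol (C18 epimers) | CC[C@@H](O[Si](C)(C)C(C)(C)C)[C@H]1[C@H](c2occc2C#C[Si](C(C)C)(C(C)C)C(C)C)C=C[C@H]2C(O)OC[C@@]12CCO[Si](C)(C)C(C)(C)C
F4 | step 17 | tertiary chloride at C9 of methyl ketone 25 (C9 epimers) | CC(=O)O[C@H]1C[C@@]23COC(=O)C2=CC[C@@H](c4occc4C(C)=O)[C@@H]3C(C)(Cl)[C@@H]1C
F5 | step 17 | trimethylsilyl enol ether of F4 | CC(=O)O[C@H]1C[C@@]23COC(=O)C2=CC[C@@H](c4occc4C(=C)O[Si](C)(C)C)[C@@H]3C(C)(Cl)[C@@H]1C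
F6 | step 18 | C2 allylic alcohol of 26 (C2 epimers) | CC(=O)O[C@H]1C[C@@]23COC(=O)C2=CC(O)[C@H]2c4occc4C(=O)C[C@@](C)([C@@H]1C)[C@@H]23
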